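Two questions hang over each flask: which of target, starting material and side product holds the most at the end, and how much of it there is.

| flask | starting material | coupling partner | remark | time |
|---|---|---|---|---|
| north-east | 0.075 M | 0.030 M | run made earlier |  |
| east | 0.025 M | 0.030 M | run made earlier |  |
| alder | 0.050 M | 0.0300 M |  | 25 min |
| ash | 0.050 M | 0.0390 M |  | 25 min |
| oak | 0.050 M | 0.0510 M |  | 25 min |

| run | time / min | side product / % | starting material / % | target / % |
|---|---|---|---|---|
| north-east | 0.250 | 0.7 | 98.3 | 3.4 |
| north-east | 0.833 | 0.6 | 93.6 | 6.5 |
| north-east | 1.33 | 1.2 | 89.6 | 9.8 |
| north-east | 2.00 | 0.7 | 85.4 | 13.2 |
| north-east | 3.00 | 2.3 | 80.0 | 17.7 |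
| north-east | 4.00 | 4.7 | 77.8 | 16.5 |
| north-east | 5.00 | 4.0 | 73.5 | 19.4 |
| east | 0.250 | 0 | 96.3 | 3.0 |
| east | 0.833 | 0 | 92.8 | 9.8 |
| east | 1.33 | 0 | 88.9 | 11.7 |
| east | 2.00 | 0 | 82.6 | 16.7 |
| east | 3.00 | 1.2 | 77.2 | 20.7 |
| east | 4.00 | 3.8 | 73.3 | 25.6 |
| east | 5.00 | 1.7 | 68.3 | 29.3 |

(each reading ± 1 percentage point)

* which of these there is most of at the end, counted by the starting material in it, alder (target / starting material / side product)
* which of these there is most of at the end, counted by the starting material in it, ash (target / starting material / side product)
* which of these there is most of at the end, counted by the starting material in it, oak (target / starting material / side product)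
* the largest of these amounts at the end, in percent of the starting material charged, alder
* the largest of these amounts at the end, in percent of the starting material charged, ash
* the largest of these amounts at the end, in percent of the starting material charged, oak

- in percentages every species weighs as the starting material in it: one side product counts as two
- steps that have been proposed: starting material + coupling partner <-> target + by-product; starting material + target -> side product

Side product forms when starting material meets target, so I wrote its rate as κ times those two concentrations. Target bent in the north-east run, which gained 13.2% by 2.00 min and 6.2 percentage points in the 3.00 min after that, so I did not treat its rise as a straight line. With side product counting double, its percentage at the last reading is then 2·κ·a·S·M, where a is the starting material charged, S the area under the target fraction against time, taken as two straight pieces that meet at the reading of 2.00 min, and M the mean of unity and the final starting fraction.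

I had two ways to κ. The area S came to 0.621 min in the north-east run and 0.857 min in the east run. The side product column at the last reading gave 0.00825 M⁻¹ s⁻¹ in the north-east run and 0.00786 M⁻¹ s⁻¹ in the east run. The gap left in the balance by starting material and target gave 0.0146 M⁻¹ s⁻¹ and 0.0111 M⁻¹ s⁻¹. One constant should serve both runs, and the gap values lay further apart than the column values. The gap also carries the scatter of two readings, so I took it for the cheat. I kept the mean of the column values as the drain constant κ, the second-order rate constant of the loss of target, 0.00805 M⁻¹ s⁻¹.

The runs stop before the first step levels off, so its equilibrium constant K = 0.600 was my judgement, not a reading. Let x be the by-product concentration, s the side product concentration and b the coupling partner charged; then K = x(x−s)/[(a−x−s)(b−x)]. I assumed this balance held throughout and went round it for alder.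

With s at nil, x was 0.0165 M. Running that state's drain for 25 min gave s = 6.67 mM, which overshoots. Putting it back gave x = 0.0176 M. The true drain should lie between the two states, so I averaged their rates and got s = 5.03 mM.

The final pass for alder gave x = 0.0173 M, hence starting material 55.4%. Keeping alder's s, ash gave x = 0.0198 M and starting material 50.4%. Oak gave x = 0.0224 M and starting material 45.2%, still ahead of its target at 34.7%.

The forecast named starting material for alder at 52%, starting material for ash at 46% and starting material for oak at 41%, on the ground that “side product formation slowly drains target”.

    starting material + coupling partner ⇌ target + by-product (K = 0.570, k = 0.0530 M⁻¹ s⁻¹)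
    starting material + target → side product (k = 0.0110 M⁻¹ s⁻¹)

The flask gave starting material at 53.8% in alder, starting material at 47.8% in ash and starting material at 41.9% in oak. At the end of oak 30.7% of target stood in the flask, and the net rate making it was 0.0932 of the net rate using it up. Applied to the simulated amounts of alder from 12.5 min to the end, κ gave 8.4 points of new side product against 11 points found. For oak left until 1.0 h, κ gave 16 points after 25 min, and side product rose 21 points to 48.4%.

The earlier runs and the new flask are simulated for substances that don't exist; the scatter is artificial.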